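**Target:** 2-[(3R,5S)-5-[(9E,11E,13E)-hexadeca-9,11,13-trien-1-yl]-3,5-dimethyl-1,2-dioxolan-3-yl]acetic acid (17). The acetic acid arm and the long chain are trans on the ring.

**Retrosynthetic overview**
1. 17 ⇒ methyl ester 16 ⇒ B-alkyl Suzuki disconnection of the side chain: terminal alkene 12 + (E,E,E)-iodotriene 14 (one step from dienal 13).
2. 12 ⇒ anomeric acetate 9: the C3–CH2CO2Me bond comes from a peroxycarbenium ion and a ketene silyl acetal, with the ring kept intact.
3. Key step: the 1,2-dioxolane (the only ring, formed in step 3) ⇒ E-enone 6 + H2O2. Asymmetric conjugate hydroperoxidation makes the C5–O bond and sets C5; hemiketalisation makes the C3–O bond.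
4. 6 ⇒ enyne 3 (carboalumination/acylation) ⇒ 8-bromooct-1-ene 1 + acetylide 2.

Assumption: the quinidine-derived 9-amino(9-deoxy)epi amine is taken to deliver H2O2 to the Si face of C4 of E-enone 6 (giving 5S); if the first run shows the opposite sense, its quinine-derived pseudo-enantiomer is used with nothing else changed.

**Route**

Step 1
Reactants: 1 8-bromooct-1-ene; 2 lithium acetylide ethylenediamine complex (LiC≡CH·H2NCH2CH2NH2)
Product: 3 dec-1-en-9-yne
Conditions: DMSO, 10 °C to rt
Reagents that add atoms: none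
Why: SN2 alkylation of the acetylide by the unhindered primary bromide; no stereocentre is formed and the terminal alkene is inert.

Step 2
Reactants: 3 dec-1-en-9-yne; 4 acetyl chloride
Product: 6 (E)-4-methyldodeca-3,11-dien-2-one, via alkenylalane 5 (not isolated)
Conditions: Me3Al (2 equiv), Cp2ZrCl2 (0.25 equiv), CH2Cl2, 0 °C to rt; excess Me3Al evaporated; then 4, Pd(PPh3)4 (5 mol%), THF, 0 °C to rt
Reagents that add atoms: trimethylaluminium, C[Al](C)C
Why: Negishi zirconium-catalysed carboalumination adds CH3 and Al syn across the terminal alkyne (the isolated alkene reacts far more slowly), and Pd-catalysed acylation of alkenylalane 5 with 4 proceeds with retention, fixing the E geometry on which the facial sense of step 3 depends.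

Step 3
Reactants: 6 (E)-4-methyldodeca-3,11-dien-2-one
Product: 8 (5S)-3,5-dimethyl-5-(oct-7-en-1-yl)-1,2-dioxolan-3-ol (both C3 epimers), via hydroperoxy ketone 7 (not isolated)
Conditions: 50% aq. H2O2 (3 equiv), 9-amino(9-deoxy)epiquinidine·2 CF3CO2H (10 mol%), 1,4-dioxane, 20 °C, 36 h
Reagents that add atoms: hydrogen peroxide, OO
Why: Proposed new method: the primary ammonium salt condenses with the enone to an iminium ion, whose protonated quinuclidine holds H2O2 and delivers it to the Si face of the β,β-disubstituted carbon of the E-isomer (giving 5S); hydrolysis to 7 and 5-exo hemiketalisation then close the ring through the second C–O bond and take the adduct out of the retro-addition equilibrium. The closest known reactions are the primary-amine-catalysed asymmetric hydroperoxidation of β-monosubstituted enones and the racemic H2O2 addition to mesityl oxide; new here is a tetrasubstituted C–O stereocentre from an acyclic β,β-dialkyl enone, which requires C–O formation to outrun E/Z scrambling of the iminium ion through its dienamine (hence high H2O2 concentration and low temperature).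

Step 4
Reactants: 8 (5S)-3,5-dimethyl-5-(oct-7-en-1-yl)-1,2-dioxolan-3-ol
Product: 9 (5S)-3,5-dimethyl-5-(oct-7-en-1-yl)-1,2-dioxolan-3-yl acetate (both C3 epimers)
Conditions: Ac2O, pyridine, DMAP (cat.), CH2Cl2, 0 °C
Reagents that add atoms: acetic anhydride, CC(=O)OC(C)=O
Why: O-acylation of the peroxyhemiketal hydroxyl (the ring form dominates over 7) gives an ionisable anomeric acetate; C5 is untouched and the C3 epimer mixture does not matter because C3 becomes planar in step 5.

Step 5
Reactants: 9 (5S)-3,5-dimethyl-5-(oct-7-en-1-yl)-1,2-dioxolan-3-yl acetate; 10 tert-butyl[(1-methoxyethenyl)oxy]dimethylsilane (ketene silyl acetal of methyl acetate)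
Product: 12 methyl 2-[(3R,5S)-3,5-dimethyl-5-(oct-7-en-1-yl)-1,2-dioxolan-3-yl]acetate, via peroxycarbenium ion 11 (not isolated)
Conditions: 10 (2 equiv), TMSOTf (0.2 equiv), CH2Cl2, −78 °C; SiO2 chromatography to remove the C3 epimer
Reagents that add atoms: none
Why: Lewis-acid ionisation of the acetate gives peroxycarbenium ion 11, trapped by the ketene silyl acetal in a Mukaiyama-type substitution known for 3-alkoxy- and 3-acetoxy-1,2-dioxolanes; C3 is set under substrate control by attack anti to the larger C5 chain, but only modestly (about 1.5–2:1 expected), so the (3S,5S) epimer is separated, while C5 is not affected.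

Step 6
Reactants: 13 (2E,4E)-hepta-2,4-dienal
Product: 14 (1E,3E,5E)-1-iodoocta-1,3,5-triene
Conditions: CrCl2 (6 equiv), CHI3 (2 equiv), THF, 0 °C, dark; used at once
Reagents that add atoms: iodoform, IC(I)I
Why: Takai olefination; the gem-dichromium species from CHI3 and CrCl2 adds to the aldehyde and eliminates to the E-alkenyl iodide, leaving the existing E,E-diene untouched.

Step 7
Reactants: 12 methyl 2-[(3R,5S)-3,5-dimethyl-5-(oct-7-en-1-yl)-1,2-dioxolan-3-yl]acetate; 14 (1E,3E,5E)-1-iodoocta-1,3,5-triene
Product: 16 methyl 2-[(3R,5S)-5-[(9E,11E,13E)-hexadeca-9,11,13-trien-1-yl]-3,5-dimethyl-1,2-dioxolan-3-yl]acetate, via alkylborane 15 (not isolated)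
Conditions: 9-BBN (1.3 equiv), THF, 0 °C to rt; then 14 (1.3 equiv), Pd(dppf)Cl2 (5 mol%), AsPh3 (5 mol%), Cs2CO3 (3 equiv), DMF/H2O, rt, dark
Reagents that add atoms: none
Why: Anti-Markovnikov hydroboration of the only terminal alkene followed by B-alkyl Suzuki–Miyaura coupling with retention of the iodide geometry; the ester and the fully substituted dialkyl peroxide are expected to survive 9-BBN and room-temperature Pd catalysis, and no stereocentre is touched.

Step 8
Reactants: 16 methyl 2-[(3R,5S)-5-[(9E,11E,13E)-hexadeca-9,11,13-trien-1-yl]-3,5-dimethyl-1,2-dioxolan-3-yl]acetate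
Product: 17 2-[(3R,5S)-5-[(9E,11E,13E)-hexadeca-9,11,13-trien-1-yl]-3,5-dimethyl-1,2-dioxolan-3-yl]acetic acid
Conditions: LiOH·H2O (3 equiv), THF/H2O 3:1, 0 °C to rt; then 1 M HCl to pH 4, 0 °C
Reagents that add atoms: lithium hydroxide, [Li+].[OH-]
Why: Ester saponification; the peroxide carbons carry no hydrogen, so Kornblum–DeLaMare cleavage is impossible, both stereocentres are quaternary and cannot epimerise, and cold brief acidification spares the triene.

**Compound list**
1 | 8-bromooct-1-ene | C=CCCCCCCBr | starting material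
2 | lithium acetylide ethylenediamine complex | [Li+].[C-]#C.NCCN | starting material
3 | dec-1-en-9-yne | C=CCCCCCCC#C | intermediate
4 | acetyl chloride | CC(=O)Cl | starting material
5 | dimethyl[(1E)-2-methyldeca-1,9-dien-1-yl]alane | C=CCCCCCC/C(C)=C/[Al](C)C | intermediate
6 | (E)-4-methyldodeca-3,11-dien-2-one | C=CCCCCCC/C(C)=C/C(C)=O | intermediate
7 | (4S)-4-hydroperoxy-4-methyldodec-11-en-2-one | C=CCCCCCC[C@](C)(OO)CC(C)=O | intermediate
8 | (5S)-3,5-dimethyl-5-(oct-7-en-1-yl)-1,2-dioxolan-3-ol (both C3 epimers) | C=CCCCCCC[C@@]1(C)CC(C)(O)OO1 | intermediate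
9 | (5S)-3,5-dimethyl-5-(oct-7-en-1-yl)-1,2-dioxolan-3-yl acetate (both C3 epimers) | C=CCCCCCC[C@@]1(C)CC(C)(OC(C)=O)OO1 | intermediate
10 | tert-butyl[(1-methoxyethenyl)oxy]dimethylsilane | C=C(OC)O[Si](C)(C)C(C)(C)C | starting material
11 | (5S)-3,5-dimethyl-5-(oct-7-en-1-yl)-1,2-dioxolan-3-ylium triflate (peroxycarbenium ion pair) | C=CCCCCCC[C@@]1(C)CC(C)=[O+]O1.[O-]S(=O)(=O)C(F)(F)F | intermediate
12 | methyl 2-[(3R,5S)-3,5-dimethyl-5-(oct-7-en-1-yl)-1,2-dioxolan-3-yl]acetate | C=CCCCCCC[C@@]1(C)C[C@](C)(CC(=O)OC)OO1 | intermediate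
13 | (2E,4E)-hepta-2,4-dienal | CC/C=C/C=C/C=O | starting material
14 | (1E,3E,5E)-1-iodoocta-1,3,5-triene | CC/C=C/C=C/C=C/I | intermediate
15 | methyl 2-[(3R,5S)-5-[8-(9-borabicyclo[3.3.1]nonan-9-yl)octyl]-3,5-dimethyl-1,2-dioxolan-3-yl]acetate | C1CCC2CCCC1B2CCCCCCCC[C@@]3(C)C[C@](C)(CC(=O)OC)OO3 | intermediate
16 | methyl 2-[(3R,5S)-5-[(9E,11E,13E)-hexadeca-9,11,13-trien-1-yl]-3,5-dimethyl-1,2-dioxolan-3-yl]acetate | CC/C=C/C=C/C=C/CCCCCCCC[C@@]1(C)C[C@](C)(CC(=O)OC)OO1 | intermediate
17 | 2-[(3R,5S)-5-[(9E,11E,13E)-hexadeca-9,11,13-trien-1-yl]-3,5-dimethyl-1,2-dioxolan-3-yl]acetic acid | CC/C=C/C=C/C=C/CCCCCCCC[C@@]1(C)C[C@](C)(CC(=O)O)OO1 | target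

**Step count**
Total: 8 steps. Longest linear sequence: 7 steps (1, 2, 3, 4, 5, 7, 8); step 6 is a one-step branch.

**Three steps most likely to fail, with fallbacks**

Step 3 (the proposed asymmetric hydroperoxidation). The risks are low ee from E/Z scrambling of the iminium ion through its dienamine, slow addition at the hindered β-carbon, and epoxide formation instead of hemiketal. The fallback uses known chemistry and replaces asymmetric catalysis by racemic synthesis and resolution. It sets out from 6. Addition of aqueous H2O2 with an achiral primary ammonium salt such as benzhydrylammonium trifluoroacetate (the racemic counterpart of the known amine-catalysed reaction and of the classical addition to mesityl oxide) gives racemic 3,5-dimethyl-5-(oct-7-en-1-yl)-1,2-dioxolan-3-ol F1. Acetylation as in step 4 gives racemic 3,5-dimethyl-5-(oct-7-en-1-yl)-1,2-dioxolan-3-yl acetate F2. Substitution with 10 as in step 5 and removal of the cis diastereomer give racemic methyl 2-[(3R*,5S*)-3,5-dimethyl-5-(oct-7-en-1-yl)-1,2-dioxolan-3-yl]acetate F3. Preparative chiral SFC on a polysaccharide phase separates the enantiomers; the (3R,5S) enantiomer is 12, where the fallback comes back to the route.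

Step 5 (substitution at C3). The risks are poor diastereoselectivity and Lewis-acid fragmentation of peroxycarbenium ion 11. The fallback closes the ring by a second C–O bond formation (intramolecular conjugate addition of the hydroperoxide) instead of C–C bond formation on the cation. It sets out from 8. 2-Methoxypropene with pyridinium p-toluenesulfonate traps the open hydroperoxy ketone as (4S)-4-[(2-methoxypropan-2-yl)peroxy]-4-methyldodec-11-en-2-one F4. Horner–Wadsworth–Emmons olefination with trimethyl phosphonoacetate and NaH in THF gives methyl (5S)-5-[(2-methoxypropan-2-yl)peroxy]-3,5-dimethyltrideca-2,12-dienoate F5 (mainly 2E; both geometries cyclise). Aqueous acetic acid in THF removes the ketal to give methyl (2E,5S)-5-hydroperoxy-3,5-dimethyltrideca-2,12-dienoate F6. Et2NH in CF3CH2OH then effects 5-exo peroxy-oxa-Michael closure to 12 and its C3 epimer, separated as before; the fallback comes back at 12. This does not by itself improve the C3 selectivity, which is expected to be low here too.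

Step 7 (hydroboration and Suzuki coupling beside a peroxide). The risks are attack of the borane or zerovalent palladium on the O–O bond and decomposition of iodotriene 14. The fallback builds the triene by olefination instead of cross-coupling. It sets out from 12. Linear-selective hydroformylation (Rh(acac)(CO)2, Xantphos, CO/H2, toluene, 60 °C) gives methyl 2-[(3R,5S)-3,5-dimethyl-5-(9-oxononyl)-1,2-dioxolan-3-yl]acetate F7. The olefination partner is made from 13: NaBH4 reduction gives (2E,4E)-hepta-2,4-dien-1-ol F8; Mitsunobu reaction with 1-phenyl-1H-tetrazole-5-thiol (PPh3, DIAD) gives 5-{[(2E,4E)-hepta-2,4-dien-1-yl]sulfanyl}-1-phenyl-1H-tetrazole F9; oxidation with H2O2 and (NH4)6Mo7O24 gives 5-{[(2E,4E)-hepta-2,4-dien-1-yl]sulfonyl}-1-phenyl-1H-tetrazole F10. Julia–Kocienski olefination of F7 with F10 (KN(SiMe3)2 added to the mixture in DME at −60 °C), with I2-catalysed isomerisation to the all-E triene if needed, gives 16, where the fallback comes back to the route.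

**Further compounds**
F1 | step 3 | rac-3,5-dimethyl-5-(oct-7-en-1-yl)-1,2-dioxolan-3-ol (racemate, both C3 epimers) | C=CCCCCCCC1(C)CC(C)(O)OO1
F2 | step 3 | rac-3,5-dimethyl-5-(oct-7-en-1-yl)-1,2-dioxolan-3-yl acetate (racemate, both C3 epimers) | C=CCCCCCCC1(C)CC(C)(OC(C)=O)OO1
F3 | step 3 | rac-methyl 2-[(3R*,5S*)-3,5-dimethyl-5-(oct-7-en-1-yl)-1,2-dioxolan-3-yl]acetate (racemate, relative configuration as in 12) | C=CCCCCCCC1(C)CC(C)(CC(=O)OC)OO1
F4 | step 5 | (4S)-4-[(2-methoxypropan-2-yl)peroxy]-4-methyldodec-11-en-2-one | C=CCCCCCC[C@](C)(OOC(C)(C)OC)CC(C)=O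
F5 | step 5 | methyl (2E,5S)-5-[(2-methoxypropan-2-yl)peroxy]-3,5-dimethyltrideca-2,12-dienoate | C=CCCCCCC[C@](C)(OOC(C)(C)OC)C/C(C)=C/C(=O)OC
F6 | step 5 | methyl (2E,5S)-5-hydroperoxy-3,5-dimethyltrideca-2,12-dienoate | C=CCCCCCC[C@](C)(OO)C/C(C)=C/C(=O)OC
F7 | step 7 | methyl 2-[(3R,5S)-3,5-dimethyl-5-(9-oxononyl)-1,2-dioxolan-3-yl]acetate | O=CCCCCCCCC[C@@]1(C)C[C@](C)(CC(=O)OC)OO1
F8 | step 7 | (2E,4E)-hepta-2,4-dien-1-ol | CC/C=C/C=C/CO
F9 | step 7 | 5-{[(2E,4E)-hepta-2,4-dien-1-yl]sulfanyl}-1-phenyl-1H-tetrazole | CC/C=C/C=C/CSc1nnnn1-c2ccccc2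
F10 | step 7 | 5-{[(2E,4E)-hepta-2,4-dien-1-yl]sulfonyl}-1-phenyl-1H-tetrazole | CC/C=C/C=C/CS(=O)(=O)c1nnnn1-c2ccccc2
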